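## The problem

The target, (3R)-6,8-dihydroxy-3-[(9S)-9-hydroxyundecyl]isochroman-1-one (13), is a resorcylic 3,4-dihydroisocoumarin. A benzene ring (ring A) is fused through C4a–C8a to a six-membered lactone (ring B: C1, O2, C3, C4), and C3 carries an eleven-carbon chain. A synthesis must join three parts: the 2,4-dioxygenated benzoyl unit, the two ring carbons C3 and C4, and the chain. There are two stereocentres, C3 (R) in ring B and C9' (S) in the chain. Eight methylene groups separate them, so neither can direct the other and each needs its own reagent or catalyst control. The free resorcinol is easily oxidised, the lactone opens under strong aqueous base, and the C9' carbinol can be substituted or eliminated under strongly acidic conditions, so phenols and carbinol are carried masked and released last. The key step rests on one feature: in 2,4-dimethoxybenzoic acid (9) the carbon that becomes C4a is the only free position ortho to the carboxyl group, because the other ortho carbon (the future C8) bears a methoxy group. Since C3 is the only stereocentre of the bicycle, ring B can be closed first as the flat isocoumarin (C3=C4) and C3 set afterwards by a face-selective hydrogenation.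

## Retrosynthesis

**13 ⇐ 12 (ether cleavage).** The two aryl O–CH3 bonds and the C9' O–Si bond are cut. Methyl ethers come with the commercial acid 9 and survive every later step, and a tert-butyldimethylsilyl (TBS) ether on C9' tolerates ylide chemistry, C–H activation and hydrogenation. Benzyl ethers would allow a milder release but would need a non-commercial acid and a second deprotection. Precursor 12 has no free hydroxyl and the same skeleton. The forward step must cleave three ethers with one Lewis acid without breaking the C3–O bond or substituting C9'.

**12 ⇐ 11 (retro-hydrogenation).** The C3–H and C4–H bonds are removed to give the isocoumarin 11. The neighbouring cuts are lactonisation of a preformed chiral carbinol or opening of a chiral epoxide by an ortho-metalated benzoate. Both force the chain to carry both stereocentres before it meets the arene. The hydrogenation keeps the chain at one stereocentre and lets a catalyst read a planar ring. Precursor 11 has no ring stereocentre. The forward step needs high face selectivity on a 3-alkyl, 8-methoxy isocoumarin and must leave arene, lactone and silyl ether alone.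

**11 ⇐ 8 + 9 (key disconnection).** The C4a–C4 and O2–C3 bonds are cut, passing through keto acid 10. This splits the molecule into the commercial acid 9 and the keto sulfoxonium ylide 8. An oxidative annulation with an alkyne would make the same two bonds but leaves the C3/C4 regiochemistry open and needs a stoichiometric oxidant. A Sonogashira–cyclisation sequence would need a halide at the crowded C6 of the acid and can close five-membered instead. Lateral metalation of a toluate needs strong base on an enolisable acyl donor. The ylide route is redox-neutral, and its ketone carbon can only become C3. The forward step needs C–H cleavage at the single free ortho position and dehydration of 10 to the enol lactone.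

**8 ⇐ 5 + 6 (acylation of a sulfur ylide).** The bond between the ylide carbon (future C4) and the ketone carbon (future C3) is cut. This gives the methyl ester 5 and trimethylsulfoxonium iodide (6), which is deprotonated in the flask to the methylide 7. The ester is the simplest acyl donor that needs no activation. The forward step must acylate 7 faster than 7 deprotonates the ester at its α-carbon.

**5 ⇐ 4 ⇐ 3 (oxidative alkene cleavage, silylation).** The ester carbon of 5 comes from the internal alkene carbon of 4, and the terminal CH2 is lost. A terminal alkene is an inert placeholder for the carboxyl group during the organozinc step. Removing the silyl group leads back to alcohol 3. The cleavage must deliver the ester oxidation state directly and spare the silyl ether.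

**3 ⇐ 1 + 2 (enantioselective ethyl addition).** The C9'–C10' bond is cut to 10-undecenal (1) and diethylzinc (2). Both are commercial, and the cut creates the only chain stereocentre in the first step. The alternative of opening a chiral C4 epoxide with a long-chain Grignard reagent is equally short but needs a less common bromide. The forward step needs high enantioselectivity on an unbranched aliphatic aldehyde.

## Roads not taken

**Alternative 1:** Organocatalytic annulation of a homophthalic anhydride with the chain aldehyde. The cut is C3–C4 and O2–C1. In the forward step a cinchona-derived squaramide base would catalyse addition of the enol of 6,8-dimethoxyisochromane-1,3-dione A1 to (10S)-10-(tert-butyldimethylsilyloxy)dodecanal A2. The resulting alkoxide opens the anhydride at the aryl carbonyl and gives (3R)-6,8-dimethoxy-1-oxo-3-[(9S)-9-(tert-butyldimethylsilyloxy)undecyl]isochromane-4-carboxylic acid A3 as both C4 epimers.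
- Merits: ring B and C3 arise together, without metal and at ambient pressure. A2 is one reduction away from ester 5, so the chain costs the same.
- Weak points: A1 is not commercial and takes several steps to make. The high selectivities of this reaction type are established mainly for aromatic aldehydes, and A2 is linear and enolisable. The C4 carboxyl group of A3 is an arylacetic acid and does not leave spontaneously; a forcing thermal or radical decarboxylation is needed to reach 12.
- Comparison: this road is better in stereochemical economy, since it needs no separate hydrogenation. The chosen plan sets against it a commercial arene, no excision step, and a hydrogenation whose substrate class (3-alkyl, 8-alkoxy isocoumarins) matches 11 directly.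

**Alternative 2:** Photochemical Wolff rearrangement and Danheiser benzannulation on an enantiopure dihydropyranone. Ring A is cut at C5–C6, C7–C8 and C8–C8a, with C4a–C5 formed by a 1,2-shift. Irradiation of (6R)-4-(2-diazoacetyl)-6-[(9S)-9-(tert-butyldimethylsilyloxy)undecyl]-5,6-dihydro-2H-pyran-2-one A4 would give a vinylketene. This adds ethoxyacetylene A5, and ring opening and electrocyclisation give (3R)-6-ethoxy-8-hydroxy-3-[(9S)-9-(tert-butyldimethylsilyloxy)undecyl]isochroman-1-one A6.
- Merits: C3 is fixed before the arene exists, so no late enantioselective step is needed. The two phenol oxygens emerge differentiated and the substitution pattern is unambiguous.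
- Weak points: a benzene ring that can be bought is built from scratch. A4 needs its own enantioselective lactone synthesis, a C4 acyl group and a diazo transfer. A5 is volatile and costly, and the photochemical step scales poorly. The ethyl ether of A6 still needs the same boron-halide dealkylation as 12, so the end-game is not improved.
- Comparison: this road is better only in being independent of a catalytic hydrogenation. The chosen plan is several steps shorter.

**Alternative 3:** Biomimetic aldol aromatisation of a diketo-dioxinone. The cut is C4a–C8a. A tertiary amine would promote an intramolecular aldol in 6-[(6R,15S)-6,15-bis(tert-butyldimethylsilyloxy)-2,4-dioxoheptadecyl]-2,2-dimethyl-4H-1,3-dioxin-4-one A7. Dehydration and enolisation then give 7-hydroxy-2,2-dimethyl-5-[(2R,11S)-2,11-bis(tert-butyldimethylsilyloxy)tridecyl]-4H-benzo[d][1,3]dioxin-4-one A8. Desilylation and lactonisation with loss of the ketal would lead to 13.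
- Merits: the aromatisation is mild, and the phenols are never methylated. The end-game is gentler than that of the chosen plan, which is a real advantage.
- Weak points: A7 must carry both stereocentres before any ring exists, so the chain synthesis is long and linear. Its tricarbonyl array is labile. The C6 silyloxy group is β to the ketone that becomes C4a and can be lost by elimination under the basic aromatisation conditions.
- Comparison: this road has the better last step. The chosen plan sets against it seven steps from commercial materials and a single, robust ring-forming step, and accepts the harsher final dealkylation.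

Key step: step 5

Assumption: the sense of induction of the ruthenium carbene–diamine catalyst is fixed by its ligand antipodes; the pair written in step 6 is taken as the one that adds hydrogen to the C3 Si face, and the mirror-image pair is used if the sense proves opposite.

## Route

Step 1
Reactants: 1 10-undecenal; 2 diethylzinc
Product: 3 (3S)-tridec-12-en-3-ol
Conditions: Et2Zn (2.0 equiv), Ti(OiPr)4 (1.2 equiv), (1R,2R)-N,N'-bis(trifluoromethanesulfonyl)cyclohexane-1,2-diamine (4 mol %), toluene, −20 °C; aq. HCl
Reagents that add atoms: diethylzinc (2), CC[Zn]CC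
Why: Catalytic enantioselective addition of a dialkylzinc to an aldehyde under titanium–bis(sulfonamide) catalysis, which is effective for unbranched aliphatic aldehydes; the (1R,2R) ligand delivers ethyl to the aldehyde Si face and sets the S carbinol (future C9'), and the terminal alkene is inert.

Step 2
Reactants: 3 (3S)-tridec-12-en-3-ol
Product: 4 tert-butyldimethyl{[(3S)-tridec-12-en-3-yl]oxy}silane
Conditions: TBSCl (1.2 equiv), imidazole (2.5 equiv), DMF, rt
Reagents that add atoms: tert-butyldimethylsilyl chloride, CC(C)(C)[Si](C)(C)Cl
Why: Standard imidazole-promoted silylation of a secondary alcohol; no bond to the stereocentre is broken.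

Step 3
Reactants: 4 tert-butyldimethyl{[(3S)-tridec-12-en-3-yl]oxy}silane
Product: 5 methyl (10S)-10-(tert-butyldimethylsilyloxy)dodecanoate
Conditions: O3, NaOH (2.5 M in MeOH, 5 equiv), CH2Cl2, −78 °C; then H2O
Reagents that add atoms: ozone, [O-][O+]=O; methanol, CO
Why: Ozonolysis in methanolic NaOH converts a terminal alkene directly into the methyl ester (methanol traps the carbonyl oxide, and the aldehyde hemiacetal is oxidised by ozone); the silyl ether and the remote stereocentre are untouched at −78 °C.

Step 4
Reactants: 5 methyl (10S)-10-(tert-butyldimethylsilyloxy)dodecanoate; 6 trimethylsulfoxonium iodide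
Product: 8 dimethylsulfoxonium (11S)-11-(tert-butyldimethylsilyloxy)-2-oxotridecylide [Me2S(O)=CH–C(=O)–(CH2)8–CH(OTBS)–CH2CH3], via dimethylsulfoxonium methylide 7 (not isolated)
Conditions: 6 (3 equiv), KOtBu (3 equiv), THF, reflux; then 5, 0 °C → rt
Reagents that add atoms: trimethylsulfoxonium iodide (6), C[S+](C)(C)=O.[I-]
Why: Acylation of the Corey–Chaykovsky methylide by a methyl ester; the first-formed β-keto sulfoxonium salt is deprotonated in the flask to the stabilised keto ylide, and the silyl ether is inert to these conditions.

Step 5
Reactants: 8 dimethylsulfoxonium (11S)-11-(tert-butyldimethylsilyloxy)-2-oxotridecylide; 9 2,4-dimethoxybenzoic acid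
Product: 11 6,8-dimethoxy-3-[(9S)-9-(tert-butyldimethylsilyloxy)undecyl]-1H-isochromen-1-one (the isocoumarin), via keto acid 10 (not isolated)
Conditions: [Cp*RhCl2]2 (4 mol %), AgSbF6 (16 mol %), NaOAc (0.5 equiv), ClCH2CH2Cl, 100 °C
Reagents that add atoms: none
Why: Chloride abstraction by AgSbF6 gives a cationic Cp*Rh species (trivalent rhodium) that binds the carboxylate of 9 and cleaves the only free ortho C–H bond (future C4a) by acetate-assisted concerted metalation–deprotonation, forming a five-membered rhodacycle. Ylide 8 binds through carbon and expels dimethyl sulfoxide to give a rhodium carbene; migratory insertion of the aryl group forms C4a–C4, and protodemetalation releases keto acid 10 and the catalyst, so the process is redox-neutral. Under the same warm, mildly acidic conditions the carboxyl oxygen of 10 adds to the ketone (6-exo-trig) and the lactol loses water, which forms O2–C3 and closes ring B as the enol lactone 11. The closest known reaction type is the annulation of benzoic acids with α-keto sulfoxonium ylides to 3-substituted isocoumarins under trivalent rhodium, trivalent iridium or divalent ruthenium catalysis. No stereocentre is formed, and C9' is eight methylenes from any reacting atom. The step needs site selectivity on the arene and regiochemistry in ring B: the first is secured because C8 is blocked by methoxy, the second because the ylide carbon can only become C4 and its ketone carbon C3. The silyl ether is protected by running in 1,2-dichloroethane with acetate buffer instead of an acidic fluorinated alcohol.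

Step 6
Reactants: 11 6,8-dimethoxy-3-[(9S)-9-(tert-butyldimethylsilyloxy)undecyl]-1H-isochromen-1-one
Product: 12 (3R)-6,8-dimethoxy-3-[(9S)-9-(tert-butyldimethylsilyloxy)undecyl]isochroman-1-one
Conditions: H2 (50 bar), ruthenium carbene–diamine precatalyst [from Ru(cod)(2-methylallyl)2, 1,3-bis[(S)-1-(1-naphthyl)ethyl]imidazolinium tetrafluoroborate, KOtBu and (S,S)-1,2-diphenylethylenediamine; 2 mol %], NaOtBu (10 mol %), toluene, 25 °C
Reagents that add atoms: none
Why: Catalyst-controlled asymmetric hydrogenation of a 3-substituted isocoumarin by a chiral divalent ruthenium carbene–diamine complex, a known transformation for 3-alkyl and 8-alkoxy isocoumarins; hydrogen delivered to the Si face of C3 (O2 > C4 > C1') gives 3R, and the remote C9' centre, the arene and the silyl ether take no part.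

Step 7
Reactants: 12 (3R)-6,8-dimethoxy-3-[(9S)-9-(tert-butyldimethylsilyloxy)undecyl]isochroman-1-one
Product: 13 (3R)-6,8-dihydroxy-3-[(9S)-9-hydroxyundecyl]isochroman-1-one
Conditions: BBr3 (6 equiv), CH2Cl2, −78 °C → rt; then H2O, 0 °C
Reagents that add atoms: none
Why: Lewis-acid ether cleavage: BBr3 complexes each ether oxygen and bromide removes methyl and silyl, the peri 8-methoxy first with carbonyl assistance; the aryl and alkyl borates hydrolyse on quench, C3 has no acidic hydrogen and is not epimerised, and an unactivated secondary alkyl borate should not ionise at or below room temperature.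

## Compound list

1 | 10-undecenal (undec-10-enal) | C=CCCCCCCCCC=O | starting material
2 | diethylzinc | CC[Zn]CC | starting material
3 | (3S)-tridec-12-en-3-ol | CC[C@H](O)CCCCCCCCC=C | intermediate
4 | tert-butyldimethyl{[(3S)-tridec-12-en-3-yl]oxy}silane | CC[C@H](O[Si](C)(C)C(C)(C)C)CCCCCCCCC=C | intermediate
5 | methyl (10S)-10-(tert-butyldimethylsilyloxy)dodecanoate | CC[C@H](O[Si](C)(C)C(C)(C)C)CCCCCCCCC(=O)OC | intermediate
6 | trimethylsulfoxonium iodide | C[S+](C)(C)=O.[I-] | starting material
7 | dimethylsulfoxonium methylide | C=S(C)(C)=O | intermediate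
8 | dimethylsulfoxonium (11S)-11-(tert-butyldimethylsilyloxy)-2-oxotridecylide | CC[C@H](O[Si](C)(C)C(C)(C)C)CCCCCCCCC(=O)C=S(C)(C)=O | intermediate
9 | 2,4-dimethoxybenzoic acid | COc1ccc(C(=O)O)c(OC)c1 | starting material
10 | 2,4-dimethoxy-6-[(11S)-11-(tert-butyldimethylsilyloxy)-2-oxotridecyl]benzoic acid | CC[C@H](O[Si](C)(C)C(C)(C)C)CCCCCCCCC(=O)Cc1cc(OC)cc(OC)c1C(=O)O | intermediate
11 | 6,8-dimethoxy-3-[(9S)-9-(tert-butyldimethylsilyloxy)undecyl]-1H-isochromen-1-one | CC[C@H](O[Si](C)(C)C(C)(C)C)CCCCCCCCC1=Cc2cc(OC)cc(OC)c2C(=O)O1 | intermediate
12 | (3R)-6,8-dimethoxy-3-[(9S)-9-(tert-butyldimethylsilyloxy)undecyl]isochroman-1-one | CC[C@H](O[Si](C)(C)C(C)(C)C)CCCCCCCC[C@@H]1Cc2cc(OC)cc(OC)c2C(=O)O1 | intermediate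
13 | (3R)-6,8-dihydroxy-3-[(9S)-9-hydroxyundecyl]isochroman-1-one | CC[C@H](O)CCCCCCCC[C@@H]1Cc2cc(O)cc(O)c2C(=O)O1 | target

## Step count and least certain steps

Total steps: 7. Longest linear sequence: 7 steps (1 to 13); acid 9 and salt 6 enter as purchased.

**Step 5 (key step).** Three things may go wrong. The electron-rich, ortho-substituted acid may lose carbon dioxide under silver and heat before C–H cleavage. The reaction may stall before dehydration. The silyl ether may be cleaved by the Lewis-acidic medium. Fallback, from ester 5 to isocoumarin 11 through keto acid 10: the C4a–C4 bond is made by lateral metalation of a toluate. Methyl 2,4-dimethoxy-6-methylbenzoate F1 is deprotonated at its benzylic methyl group with LiN(iPr)2 (2.2 equiv, THF, −78 °C). The anion is acylated by ester 5 in a Claisen-type condensation to give methyl 2,4-dimethoxy-6-[(11S)-11-(tert-butyldimethylsilyloxy)-2-oxotridecyl]benzoate F2. Saponification (KOH, aqueous ethanol, reflux, which a secondary silyl ether tolerates) gives keto acid 10. Cyclodehydration with acetic anhydride then closes ring B to 11.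

**Step 6.** Facial selectivity may be poor with a long, flexible 3-alkyl chain. Turnover may be slow next to the peri 8-methoxy group. The alkoxide base may open the lactone. Fallback, from alkene 4 to lactone 12: C3 is taken from a resolved epoxide instead of a hydrogenation.
- Alkene 4 is epoxidised (mCPBA, CH2Cl2) to tert-butyldimethyl{[(3S)-11-(oxiran-2-yl)undecan-3-yl]oxy}silane F3, as both epimers at the oxirane carbon.
- Jacobsen hydrolytic kinetic resolution uses the antipode of (salen)Co(OAc) that hydrolyses the S oxirane (salen = N,N'-bis(3,5-di-tert-butylsalicylidene)-1,2-cyclohexanediamine dianion, trivalent cobalt). It leaves tert-butyldimethyl{[(3S)-11-[(2R)-oxiran-2-yl]undecan-3-yl]oxy}silane F4 and converts the other epimer into (2S,11S)-11-(tert-butyldimethylsilyloxy)tridecane-1,2-diol F5, which is removed by chromatography.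
- Methyl 2-bromo-4,6-dimethoxybenzoate F6 undergoes bromine–magnesium exchange with iPrMgCl·LiCl (THF, −15 °C) to [3,5-dimethoxy-2-(methoxycarbonyl)phenyl]magnesium chloride F7.
- With catalytic CuI, F7 opens F4 at its unsubstituted carbon to methyl 2-[(2R,11S)-11-(tert-butyldimethylsilyloxy)-2-hydroxytridecyl]-4,6-dimethoxybenzoate F8. Its alkoxide closes onto the ortho ester on warming and gives 12. The stereocentre is not touched in the opening.

**Step 7.** The C9' borate may be substituted by bromide. The lactone C3–O bond may be cleaved. The non-chelated 6-methoxy group may be removed incompletely. Fallback, from ylide 8 to target 13: the phenols are carried as benzyl ethers so the release is a hydrogenolysis.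
- 2,4-Bis(benzyloxy)benzoic acid F9 is annulated with 8 under the conditions of step 5. This passes through 2,4-bis(benzyloxy)-6-[(11S)-11-(tert-butyldimethylsilyloxy)-2-oxotridecyl]benzoic acid F10 to 6,8-bis(benzyloxy)-3-[(9S)-9-(tert-butyldimethylsilyloxy)undecyl]-1H-isochromen-1-one F11.
- Hydrogenation as in step 6 gives (3R)-6,8-bis(benzyloxy)-3-[(9S)-9-(tert-butyldimethylsilyloxy)undecyl]isochroman-1-one F12.
- Hydrogenolysis (H2, Pd/C, ethyl acetate) gives (3R)-6,8-dihydroxy-3-[(9S)-9-(tert-butyldimethylsilyloxy)undecyl]isochroman-1-one F13.
- Aqueous HF in acetonitrile removes the silyl group and gives 13.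

## Further compounds

F1 | step 5 | methyl 2,4-dimethoxy-6-methylbenzoate | COC(=O)c1c(C)cc(OC)cc1OC
F2 | step 5 | methyl 2,4-dimethoxy-6-[(11S)-11-(tert-butyldimethylsilyloxy)-2-oxotridecyl]benzoate | CC[C@H](O[Si](C)(C)C(C)(C)C)CCCCCCCCC(=O)Cc1cc(OC)cc(OC)c1C(=O)OC
F3 | step 6 | tert-butyldimethyl{[(3S)-11-(oxiran-2-yl)undecan-3-yl]oxy}silane (both oxirane epimers) | CC[C@H](O[Si](C)(C)C(C)(C)C)CCCCCCCCC1CO1
F4 | step 6 | tert-butyldimethyl{[(3S)-11-[(2R)-oxiran-2-yl]undecan-3-yl]oxy}silane | CC[C@H](O[Si](C)(C)C(C)(C)C)CCCCCCCC[C@@H]1CO1
F5 | step 6 | (2S,11S)-11-(tert-butyldimethylsilyloxy)tridecane-1,2-diol | CC[C@H](O[Si](C)(C)C(C)(C)C)CCCCCCCC[C@H](O)CO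
F6 | step 6 | methyl 2-bromo-4,6-dimethoxybenzoate | COC(=O)c1c(Br)cc(OC)cc1OC
F7 | step 6 | [3,5-dimethoxy-2-(methoxycarbonyl)phenyl]magnesium chloride | COC(=O)c1c([Mg]Cl)cc(OC)cc1OC
F8 | step 6 | methyl 2-[(2R,11S)-11-(tert-butyldimethylsilyloxy)-2-hydroxytridecyl]-4,6-dimethoxybenzoate | CC[C@H](O[Si](C)(C)C(C)(C)C)CCCCCCCC[C@@H](O)Cc1cc(OC)cc(OC)c1C(=O)OC
F9 | step 7 | 2,4-bis(benzyloxy)benzoic acid | OC(=O)c1ccc(OCc2ccccc2)cc1OCc1ccccc1
F10 | step 7 | 2,4-bis(benzyloxy)-6-[(11S)-11-(tert-butyldimethylsilyloxy)-2-oxotridecyl]benzoic acid | CC[C@H](O[Si](C)(C)C(C)(C)C)CCCCCCCCC(=O)Cc1cc(OCc2ccccc2)cc(OCc2ccccc2)c1C(=O)O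
F11 | step 7 | 6,8-bis(benzyloxy)-3-[(9S)-9-(tert-butyldimethylsilyloxy)undecyl]-1H-isochromen-1-one | CC[C@H](O[Si](C)(C)C(C)(C)C)CCCCCCCCC1=Cc2cc(OCc3ccccc3)cc(OCc3ccccc3)c2C(=O)O1
F12 | step 7 | (3R)-6,8-bis(benzyloxy)-3-[(9S)-9-(tert-butyldimethylsilyloxy)undecyl]isochroman-1-one | CC[C@H](O[Si](C)(C)C(C)(C)C)CCCCCCCC[C@@H]1Cc2cc(OCc3ccccc3)cc(OCc3ccccc3)c2C(=O)O1
F13 | step 7 | (3R)-6,8-dihydroxy-3-[(9S)-9-(tert-butyldimethylsilyloxy)undecyl]isochroman-1-one | CC[C@H](O[Si](C)(C)C(C)(C)C)CCCCCCCC[C@@H]1Cc2cc(O)cc(O)c2C(=O)O1
A1 | alternative 1 | 6,8-dimethoxyisochromane-1,3-dione (3,5-dimethoxyhomophthalic anhydride) | COc1cc(OC)c2C(=O)OC(=O)Cc2c1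
A2 | alternative 1 | (10S)-10-(tert-butyldimethylsilyloxy)dodecanal | CC[C@H](O[Si](C)(C)C(C)(C)C)CCCCCCCCC=O
A3 | alternative 1 | (3R)-6,8-dimethoxy-1-oxo-3-[(9S)-9-(tert-butyldimethylsilyloxy)undecyl]isochromane-4-carboxylic acid (both C4 epimers) | CC[C@H](O[Si](C)(C)C(C)(C)C)CCCCCCCC[C@@H]1C(C(=O)O)c2cc(OC)cc(OC)c2C(=O)O1
A4 | alternative 2 | (6R)-4-(2-diazoacetyl)-6-[(9S)-9-(tert-butyldimethylsilyloxy)undecyl]-5,6-dihydro-2H-pyran-2-one | CC[C@H](O[Si](C)(C)C(C)(C)C)CCCCCCCC[C@@H]1CC(C(=O)C=[N+]=[N-])=CC(=O)O1
A5 | alternative 2 | ethoxyacetylene | CCOC#C
A6 | alternative 2 | (3R)-6-ethoxy-8-hydroxy-3-[(9S)-9-(tert-butyldimethylsilyloxy)undecyl]isochroman-1-one | CC[C@H](O[Si](C)(C)C(C)(C)C)CCCCCCCC[C@@H]1Cc2cc(OCC)cc(O)c2C(=O)O1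
A7 | alternative 3 | 6-[(6R,15S)-6,15-bis(tert-butyldimethylsilyloxy)-2,4-dioxoheptadecyl]-2,2-dimethyl-4H-1,3-dioxin-4-one | CC[C@H](O[Si](C)(C)C(C)(C)C)CCCCCCCC[C@@H](O[Si](C)(C)C(C)(C)C)CC(=O)CC(=O)CC1=CC(=O)OC(C)(C)O1
A8 | alternative 3 | 7-hydroxy-2,2-dimethyl-5-[(2R,11S)-2,11-bis(tert-butyldimethylsilyloxy)tridecyl]-4H-benzo[d][1,3]dioxin-4-one | CC[C@H](O[Si](C)(C)C(C)(C)C)CCCCCCCC[C@@H](O[Si](C)(C)C(C)(C)C)Cc1cc(O)cc2OC(C)(C)OC(=O)c12
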